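## The problem

CNP0162504.1 (33) joins two stereochemically dense halves through a three-carbon tether that carries no stereocentre. One half is a trans-decalin of the labdane type (C1–C10; C17 the methyl on C8, C18 the ester carbon on C4, C19 and C20 the methyls on C4 and C10, C11 and C12 the chain carbons on C9, C13 the carbon bearing the exocyclic methylene). The other is a 2,3,7-trioxabicyclo[4.3.0]nonan-8-one, a 1,2-dioxane trans-fused to a γ-lactone (C1' lactone carbonyl, C2' CH2, C3' methyl-bearing peroxide carbon, C4' CH–O, C5' CH2, C6' CH–OO bonded to C13). The nine stereocentres fall into a set of six (C4, C5, C6, C8, C9, C10) and a set of three (C3', C4', C6') that cannot control one another across C11–C13, so each half needs its own source of absolute configuration. In the decalin, C4, C5, C9 and C10 (4α-CO2Me, 5α-H, 9α-H, 10β-Me) are those of the abietane resin acids, and the two axial β-methyls C19 and C20 can steer both new oxygens (6α-OH, 8α-OH) into the equatorial α positions. In the bicycle the lactone oxygen on C4' and the C2' methylene are both equatorial on the dioxane chair, while the C3' methyl and the C13 substituent on C6' are axial; conjugate addition of a hydroperoxide to an unsaturated lactone would close the ring cis, and no equilibrating process would put the large group axial. Sensitive points are the O–O bond (low-valent metals, hydrides, phosphines), the C6'–H next to it (base-induced Kornblum–DeLaMare cleavage), the β-peroxy lactone (elimination from C2'), the pairs 6α-OH/C18 ester and 8α-OH/C12 acid (both lactonise) and the tertiary C8 alcohol. The feature on which the plan rests is that the C3' peroxide oxygen and C6' are 1,4-related through C4'–C5', while the C4' oxygen and C1' are γ-related through C3'–C2'. An acyclic C3' hydroperoxide with a leaving group on C6', a hydroxyl on C4' and an ester at C1' can therefore close the dioxane 6-exo-tet and the lactone 5-exo-trig, and its anti O/O relationship at C3'/C4' is that of an opened E-epoxide.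

## Retrosynthesis

**33 ⇒ 32 + 18.** The C11–C12 bond is cut. Making C12–C13 instead would need an sp3–sp2 cross-coupling with a zerovalent metal and base in the presence of the O–O bond, and C13–C6' can only be made before the peroxide exists. C11–C12 forms under neutral conditions when a C11 radical adds to the terminal alkene carbon of allyl sulfone 18; β-scission of the sulfonyl radical then leaves the C13 methylene in place. Decarboxylative radical generation at the C12 acid level was weighed and set aside: the γ-hydroxy acid lactonises onto O8 unless that oxygen is masked, and a thiocarbonyl-based precursor captures a primary radical faster than a non-activated allyl sulfone does. Iodide 32 under ditin photolysis has no internal trap and tolerates free hydroxyls, so the union can be the last step with no protecting group removed after the peroxide is made. The forward step must add to the alkene faster than any radical attacks the O–O bond.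

**18 ⇒ 16 (through 17).** The O–C6' bond of the dioxane and the O–C1' bond of the lactone are cut, opening both rings to the acyclic hydroperoxy hydroxy ester sulfonate 16. The neighbouring cut at O–C3' (conjugate addition of a C6' hydroperoxide) is the usual entry to peroxylactones but gives the cis fusion and leaves C6' uncontrolled. Cutting at C6' makes the axial C6' configuration the result of a stereospecific inversion. 16 has no ring, and its three stereocentres are each set by a separate reagent-controlled step. The forward reaction must be substitution with clean inversion at a secondary allylic carbon, without transposition, ionisation or elimination.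

**16 ⇒ 15 ⇒ 14.** The C3'–OO bond is cut back to epoxide 15, and the epoxide to E-alkene 14. Opening at the tertiary carbon with inversion converts the trans-epoxide into the anti C3'-OOH/C4'-OH pair; no other route to a tertiary hydroperoxide beside a secondary alcohol is stereospecific. The epoxidation is the only point where absolute configuration enters at C3'/C4', so it must be catalyst-controlled and must leave the second, 1,1-disubstituted alkene of 14 alone. The sulfonate is installed before the peroxide because a hydroperoxide cannot be carried through a sulfonylation.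

**14 ⇒ 13 ⇒ 12 + 3.** Sulfonate 14 comes from allylic alcohol 13, and the C6'–C13 bond of 13 is cut to aldehyde 12 and bromoalkene 3. This cut sets C6' in the bond-forming step and brings in the allyl sulfone unit whole. Making C5'–C6' by allylation would instead react through the substituted end of the allyl metal. The forward reaction is a ligand-controlled chromium-mediated alkenylation, which tolerates the ester and the enolisable aldehyde.

**12 ⇒ 11 ⇒ 10 ⇒ 7 + 8; 7 ⇒ 5 ⇒ 4.** The aldehyde is taken back to silyl ether 10, and the C2'–C3' bond is cut to alkenyl iodide 7 and methyl bromoacetate 8 (used as zinc enolate 9). The trisubstituted E-alkene with a β,γ-ester is the awkward element, since olefination routes risk conjugation. Syn-hydrozirconation of alkyne 5 (from pent-3-yn-1-ol, 4) fixes the geometry, and cross-coupling keeps it.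

**3 ⇒ 1 + 2.** The C–S bond is cut; S-alkylation of sulfinate 2 by the allylic bromide of 1 gives the bromoalkene in one step.

**32 ⇒ 31 ⇒ 30 ⇒ 29.** In the decalin half C11–C12 is cut a second time, now inside γ-lactone 29. Reduction to lactol 30 and alkoxy-radical β-fragmentation give the C11 iodide and turn C12 into a formate on O8 (31); the formate is removed together with the silyl ether to give 32. This uses the lactone, the form the hydroxy acid adopts anyway, and avoids lactone opening, protection of the tertiary alcohol and decarboxylation.

**29 ⇒ 28 ⇒ 27 ⇒ 26.** The C8–O bond is cut to exocyclic alkene 27, and C8=C17 to ketone 26. Adding a methyl nucleophile to the C8 ketone was rejected: it would enter from the α face, opposite the axial C20 methyl, and give the 8β-alcohol. Hydration through the C8 radical lets oxygen enter from that same open α face, and hydroxy ester 28 closes to 29.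

**26 ⇒ 25 ⇒ 24 ⇒ 23 ⇒ 22 ⇒ 21.** The C6–O bond is cut through boronate 24 to enone 23, and the C6=C7 bond of 23 to ketone 21 through silyl enol ether 22. The C8 ketone is the only handle near C6. Conjugate borylation and oxidation with retention deliver oxygen to the α face, because both axial methyls block the β face of C6. Hydride reduction of a C6 ketone would give the axial 6β-alcohol for the same reason.

**21 ⇒ 20 ⇒ 19.** Ring C of methyl levopimarate 20 is excised by ozonolysis, leaving C8 as ketone and C12 as ester; 20 is the methyl ester of levopimaric acid 19. This acid is chosen because its homoannular diene has its double bonds at C8(14) and C12, so cleavage spares ring B. The isomeric resin acids, whose dienes reach into ring B, would lose that ring as well.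

## Roads not taken

**Alternative 1: conjunctive three-component coupling at C6'.**
- **Cut and key step:** C13–C6' and C5'–C4' are cut together. A vinyl-metal reagent adds to decalin alkenyl boronate A2, and a chiral palladium catalyst couples the resulting ate complex with alkenyl bromide A3. The C13 alkenyl group migrates from boron to the new C6' while C5' bonds to C4' at palladium, giving allylic boronate A1 with the whole carbon skeleton.
- **Merits:** C6' is set by a catalyst as a C–B bond that oxidises with retention. No sulfone is needed, no chromium step has to accept a sulfonyl-bearing bromide, and no radical meets an O–O bond. In these respects it is better than the chosen plan.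
- **Weak points:** the migrating group is a 1,1-disubstituted alkenyl unit, for which direct cross-coupling of the ate complex competes. A1 is an allylic boronate open to 1,3-boron shift. After oxidation, sulfonylation, epoxidation (the C13 alkene is no longer deactivated by a sulfone), perhydrolysis, ring closure and removal of two silyl ethers all run on the full decalin-bearing material, the last of them after the peroxide exists.
- **Against it the chosen plan sets:** the fragile peroxide sequence is run on a small fragment, and the union is the final operation.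

**Alternative 2: carboxylate-directed C–H lactonisation at C6.**
- **Cut and key step:** the C6–O bond is cut. The free C18 acid of lactone acid A5 directs Mn(pdp)(OTf)2/H2O2 to the 6α C–H bond and closes the five-membered 18,6α-lactone, giving bis-lactone A4.
- **Merits:** it makes the C6–O bond from an unfunctionalised methylene and would replace enone formation, borylation/oxidation and silylation; if it worked the decalin line would be about three steps shorter.
- **Weak points:** the C18 carboxylate has a second γ-methylene (C2) and the reagent can also oxidise remote ring A positions. The lactone bridges two peri-equatorial positions and is strained. A4 then holds two lactones, and the hindered neopentyl 18,6-lactone must be opened to the methyl ester while the 12,8-lactone is kept or handled separately.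
- **Against it the chosen plan sets:** predictable α-face delivery to C6 by the two axial methyls, and a C18 methyl ester that is never disturbed, at the cost of those extra steps.

**Alternative 3: intramolecular Diels–Alder construction of the decalin.**
- **Cut and key step:** C5–C10 and C8–C9 are cut, opening both rings to acyclic triene A7. Its bis(silyloxy)diene adds to the E-enoate to give decalin A6, setting C5, C8, C9 and C10 together.
- **Merits:** independence from resin-acid supply; both ring oxygens are present from the start.
- **Weak points:** A7 is achiral, so absolute control must come from an external catalyst. The diene needs an inward-pointing silyloxy group at C8 and must form a quaternary C10. The C4 gem-diester of A6 has to be differentiated into β-methyl and α-ester. The C9 ester is one carbon short of the chain, and the C6 enol ether must still be reduced to the equatorial alcohol.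
- **Comparison:** the chosen plan takes C4, C5, C9 and C10 from levopimaric acid in the correct absolute sense. Alternative 3 is better only if that acid cannot be sourced.

Key step: step 11

## Route

Assumption: levopimaric acid (19) and the L-fructose-derived epoxidation ketone are treated as purchased materials; both are catalogue items, and the acid is also obtainable from pine oleoresin.

Step 1
Reactants: 1 2,3-dibromopropene; 2 sodium benzenesulfinate
Product: 3 2-bromoallyl phenyl sulfone
Conditions: DMF, rt
Reagents that add atoms: none
Why: S-alkylation of the sulfinate by the allylic bromide (SN2; the vinylic bromide is inert), the standard preparation of allyl sulfones.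

Step 2
Reactants: 4 pent-3-yn-1-ol
Product: 5 tert-butyldimethyl(pent-3-yn-1-yloxy)silane
Conditions: TBSCl, imidazole, CH2Cl2, 0 °C → rt
Reagents that add atoms: tert-butyldimethylsilyl chloride, CC(C)(C)[Si](C)(C)Cl
Why: Standard silylation of a primary alcohol; the bulky ether also discourages oxygen-directed delivery of zirconium to the nearer alkyne carbon in step 3.

Step 3
Reactants: 5 tert-butyldimethyl(pent-3-yn-1-yloxy)silane
Product: 7 tert-butyl{[(E)-4-iodopent-3-en-1-yl]oxy}dimethylsilane, via alkenylzirconocene chloride 6 (not isolated)
Conditions: Cp2Zr(H)Cl, THF, rt → 45 °C; then I2, 0 °C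
Reagents that add atoms: iodine, II
Why: Schwartz hydrozirconation adds Zr–H syn across the alkyne; with a slight excess of reagent and gentle warming zirconium settles on the methyl-bearing carbon, and iodinolysis with retention gives the E-iodide in which the methyl group and the chain are cis.

Step 4
Reactants: 7 tert-butyl{[(E)-4-iodopent-3-en-1-yl]oxy}dimethylsilane; 8 methyl bromoacetate
Product: 10 methyl (E)-6-[(tert-butyldimethylsilyl)oxy]-3-methylhex-3-enoate, via zinc ester enolate 9 (not isolated)
Conditions: 8, Zn, TMSCl (cat.), THF, 40 °C; then 7, Pd(PPh3)4 (cat.), THF/DMPU, 50 °C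
Reagents that add atoms: none
Why: Negishi-type cross-coupling of a Reformatsky reagent with an alkenyl iodide forms C2'–C3' with retention of alkene geometry; the neutral zinc enolate does not move the double bond into conjugation.

Step 5
Reactants: 10 methyl (E)-6-[(tert-butyldimethylsilyl)oxy]-3-methylhex-3-enoate
Product: 11 methyl (E)-6-hydroxy-3-methylhex-3-enoate
Conditions: HF·pyridine, THF, 0 °C → rt
Reagents that add atoms: none
Why: Fluoride desilylation under mildly acidic conditions leaves the β,γ-unsaturated ester unisomerised.

Step 6
Reactants: 11 methyl (E)-6-hydroxy-3-methylhex-3-enoate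
Product: 12 methyl (E)-3-methyl-6-oxohex-3-enoate
Conditions: Dess–Martin periodinane, CH2Cl2, 0 °C → rt
Reagents that add atoms: none
Why: Dess–Martin oxidation is neutral and fast, which suits a β,γ-unsaturated aldehyde that would conjugate under basic oxidations; 12 is used at once.

Step 7
Reactants: 12 methyl (E)-3-methyl-6-oxohex-3-enoate; 3 2-bromoallyl phenyl sulfone
Product: 13 methyl (3E,6S)-6-hydroxy-3-methyl-7-[(phenylsulfonyl)methyl]octa-3,7-dienoate
Conditions: CrCl2 (cat.), chiral 2-(oxazolin-2-yl)anilide methanesulfonamide ligand (cat.; antipode giving Re-face addition), 1,8-bis(dimethylamino)naphthalene (cat.), NiCl2·2,9-dimethyl-1,10-phenanthroline (cat.), Mn, Cp2ZrCl2, LiCl, MeCN, rt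
Reagents that add atoms: none
Why: Catalytic asymmetric Nozaki–Hiyama–Kishi alkenylation: zerovalent nickel inserts into the C–Br bond, the alkenyl group passes to the chiral chromium sulfonamide complex and adds to the Re face of the aldehyde, which gives the 6S carbinol. Organochromium reagents are not basic, so the acidic sulfone methylene, the ester and the enolisable aldehyde are tolerated.

Step 8
Reactants: 13 methyl (3E,6S)-6-hydroxy-3-methyl-7-[(phenylsulfonyl)methyl]octa-3,7-dienoate
Product: 14 methyl (3E,6S)-3-methyl-6-[(methylsulfonyl)oxy]-7-[(phenylsulfonyl)methyl]octa-3,7-dienoate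
Conditions: Ms2O, Et3N, CH2Cl2, −20 °C
Reagents that add atoms: methanesulfonic anhydride, CS(=O)(=O)OS(C)(=O)=O
Why: Sulfonylation with retention at C6'; the anhydride is used so that no chloride is present to displace the allylic sulfonate, and 14 is carried on without storage.

Step 9
Reactants: 14 methyl (3E,6S)-3-methyl-6-[(methylsulfonyl)oxy]-7-[(phenylsulfonyl)methyl]octa-3,7-dienoate
Product: 15 methyl 2-[(2S,3S)-2-methyl-3-{(2S)-2-[(methylsulfonyl)oxy]-3-[(phenylsulfonyl)methyl]but-3-en-1-yl}oxiran-2-yl]acetate
Conditions: L-fructose-derived Shi ketone, Oxone, K2CO3, Bu4NHSO4 (cat.), Na2B4O7 buffer, MeCN/CH2(OMe)2/H2O, 0 °C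
Reagents that add atoms: potassium peroxymonosulfate (Oxone), [K+].[O-]S(=O)(=O)OO
Why: Shi epoxidation: the chiral dioxirane reacts with the electron-richer trisubstituted alkene and not with the 1,1-disubstituted alkene, which is deactivated by the sulfonylmethyl and sulfonyloxy groups. The L-fructose-derived ketone is needed to give S configuration at the CH carbon of this E-alkene, hence the trans 3'S,4'S epoxide.

Step 10
Reactants: 15 methyl 2-[(2S,3S)-2-methyl-3-{(2S)-2-[(methylsulfonyl)oxy]-3-[(phenylsulfonyl)methyl]but-3-en-1-yl}oxiran-2-yl]acetate
Product: 16 methyl (3R,4S,6S)-3-hydroperoxy-4-hydroxy-3-methyl-6-[(methylsulfonyl)oxy]-7-[(phenylsulfonyl)methyl]oct-7-enoate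
Conditions: H2O2 (anhydrous, in Et2O), H3PMo12O40 (cat.), Et2O, rt
Reagents that add atoms: hydrogen peroxide, OO
Why: Acid-catalysed perhydrolysis of a trisubstituted epoxide: H2O2 attacks the tertiary carbon C3' with inversion while C4' keeps its oxygen, giving the anti 3R,4S hydroxy hydroperoxide. The mild heteropolyacid in ether is chosen so that the allylic sulfonate and the ester survive.

Step 11
Reactants: 16 methyl (3R,4S,6S)-3-hydroperoxy-4-hydroxy-3-methyl-6-[(methylsulfonyl)oxy]-7-[(phenylsulfonyl)methyl]oct-7-enoate
Product: 18 (1R,4R,6S)-1-methyl-4-[3-(phenylsulfonyl)prop-1-en-2-yl]-2,3,7-trioxabicyclo[4.3.0]nonan-8-one (peroxylactone allyl phenyl sulfone), via dioxane hydroxy ester 17 (not isolated)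
Conditions: Cs2CO3, DMF, 0 °C → rt; then CSA (cat.), CH2Cl2, rt
Reagents that add atoms: none
Why: Cs2CO3 removes the hydroperoxide proton, the most acidic one, and the tertiary peroxide anion displaces the C6' methanesulfonate intramolecularly with inversion to give dioxane 17; this is the known intramolecular alkylation of hydroperoxides by sulfonates. The 1,2-dioxane closes 6-exo-tet; allylic transposition would need an eight-membered transition state, and ionisation is disfavoured by the electron-poor, sulfonylmethyl-substituted alkene. C6' is the only stereocentre formed: its configuration follows from inversion of the 6S sulfonate set in step 7 and places the alkenyl group axial, which equilibrating or conjugate-addition routes would not do. C3' and C4' are untouched and carry the anti O/O relationship from step 10, so the C4' hydroxyl and the C2' arm are both equatorial on the new chair. The γ-hydroxy ester then lactonises 5-exo-trig to the trans-fused lactone 18, under the carbonate or, after neutralisation, under camphorsulfonic acid. A weak base and low temperature are chosen to avoid alkoxide-driven fragmentation of the β-hydroxy hydroperoxide, proton loss at C6'–H of the product and deprotonation next to the sulfone.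

Step 12
Reactants: 19 levopimaric acid
Product: 20 methyl levopimarate
Conditions: MeI, K2CO3, DMF, rt
Reagents that add atoms: iodomethane, CI
Why: Carboxylate alkylation under basic conditions; acid is avoided because the homoannular diene isomerises under acid.

Step 13
Reactants: 20 methyl levopimarate
Product: 21 keto diester (trans-decalin with 4α-CO2Me, 4β-Me, 10β-Me, 8-oxo and 9β-CH2CO2Me)
Conditions: O3, NaOH, MeOH/CH2Cl2, −78 °C
Reagents that add atoms: ozone, [O-][O+]=O; methanol, CO
Why: Ozonolysis in methanolic base cleaves both double bonds of the ring C diene; each CH terminus becomes a methyl ester by base-induced dehydration of its methoxy hydroperoxide and each fully substituted terminus a ketone, so ring C is excised and ring B is untouched. The equatorial 9β side chain is the stable arrangement next to the new ketone, so C9 holds.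

Step 14
Reactants: 21 keto diester
Product: 23 enone (C6=C7 double bond, 8-oxo), via silyl enol ether 22 (not isolated)
Conditions: LDA, TMSCl, THF, −78 °C; then Pd(OAc)2, MeCN, rt
Reagents that add atoms: none
Why: Saegusa–Ito oxidation: LDA with internal silyl chloride quench enolises the ketone kinetically toward the C7 methylene (not the hindered C9–H and not the less acidic ester), and Pd(OAc)2 converts the silyl enol ether into the C6=C7 enone.

Step 15
Reactants: 23 enone
Product: 25 6α-hydroxy-8-ketone, via boryl ketone 24 (not isolated)
Conditions: B2pin2, CuCl (cat.), Xantphos (cat.), NaOtBu (cat.), MeOH, THF, rt; then NaBO3·4H2O, THF/H2O, rt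
Reagents that add atoms: sodium perborate, [Na+].[O-]OB=O
Why: Copper-catalysed conjugate borylation followed by perborate oxidation with retention. The boryl–copper adds to C6 from the α face because the β face is shielded by the axial C19 and C20 methyls, so the equatorial 6α-alcohol results.

Step 16
Reactants: 25 6α-hydroxy-8-ketone
Product: 26 6α-(triethylsilyloxy)-8-ketone
Conditions: TESCl, imidazole, DMF, 0 °C → rt
Reagents that add atoms: chlorotriethylsilane, CC[Si](CC)(CC)Cl
Why: Silylation of the β-hydroxy ketone under mild base before it can eliminate; triethylsilyl is chosen because it leaves in the same acidic methanolysis that removes the formate in step 21.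

Step 17
Reactants: 26 6α-(triethylsilyloxy)-8-ketone
Product: 27 6α-(triethylsilyloxy)-8(17)-alkene (exocyclic methylene on C8)
Conditions: Zn, CH2Br2, TiCl4, THF/CH2Cl2, 0 °C → rt
Reagents that add atoms: dibromomethane, BrCBr
Why: Takai–Lombardo methylenation is non-basic and selective for ketones over esters, which avoids elimination of the β-silyloxy group and leaves both esters.

Step 18
Reactants: 27 6α-(triethylsilyloxy)-8(17)-alkene
Product: 29 12,8α-lactone (trans-fused γ-lactone, 8β-Me, 6α-OSiEt3, C18 methyl ester), via hydroxy diester 28 (not isolated)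
Conditions: Mn(dpm)3 (cat.), PhSiH3, O2 (1 atm), i-PrOH/CH2Cl2, 0 °C → rt; then PPTS (cat.), PhMe, 60 °C
Reagents that add atoms: dioxygen, O=O
Why: Mukaiyama hydration: hydrogen-atom transfer gives the tertiary C8 radical, O2 is captured on the α face away from the axial C20 methyl, and reduction gives the 8α-alcohol with the C17 methyl axial. The equatorial hydroxyl and the equatorial C9 acetate arm then close to the trans-fused γ-lactone under mild acid.

Step 19
Reactants: 29 12,8α-lactone
Product: 30 lactol (C12 hemiacetal, both anomers)
Conditions: i-Bu2AlH, CH2Cl2, −78 °C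
Reagents that add atoms: none
Why: Partial reduction of a γ-lactone to the lactol at low temperature; the neopentyl C18 methyl ester reacts much more slowly.

Step 20
Reactants: 30 lactol
Product: 31 11-iodo 8α-formate (9β-CH2I, 8α-OCHO, 6α-OSiEt3)
Conditions: PhI(OAc)2, I2, CH2Cl2, hν (visible), rt
Reagents that add atoms: iodine, II
Why: Suárez fragmentation: the anomeric hypoiodite gives an alkoxy radical whose β-scission breaks C11–C12 and forms the formate carbonyl; the primary C11 radical is trapped by iodine. No stereocentre is involved.

Step 21
Reactants: 31 11-iodo 8α-formate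
Product: 32 11-iodo-6α,8α-diol
Conditions: HCl (cat.), MeOH, 0 °C → rt
Reagents that add atoms: none
Why: Acid-catalysed methanolysis removes the formate (attack at the unhindered formyl carbon) and the triethylsilyl ether in one operation; dilute acid at low temperature spares the tertiary alcohol and the 6-OH/C18 ester pair.

Step 22
Reactants: 32 11-iodo-6α,8α-diol; 18 peroxylactone allyl phenyl sulfone
Product: 33 CNP0162504.1
Conditions: (Bu3Sn)2, hν (sunlamp, Pyrex), PhH, 30 °C, concentrated, 32 in excess
Reagents that add atoms: none
Why: Radical allylation with an allyl sulfone under ditin photolysis: the stannyl radical abstracts iodine, the primary C11 radical adds to the terminal alkene carbon of 18, and the adduct radical expels the phenylsulfonyl radical, which regenerates a stannyl radical from the ditin. Loss of the sulfonyl radical is expected to outrun attack of the adduct radical on the neighbouring O–O bond, and the excess of 32 keeps stannyl radicals occupied with iodine abstraction; no stereocentre is formed or touched.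

## Compound list

1 | 2,3-dibromopropene | C=C(Br)CBr | starting material
2 | sodium benzenesulfinate | [Na+].[O-]S(=O)c1ccccc1 | starting material
3 | 2-bromoallyl phenyl sulfone | C=C(Br)CS(=O)(=O)c1ccccc1 | intermediate
4 | pent-3-yn-1-ol | CC#CCCO | starting material
5 | tert-butyldimethyl(pent-3-yn-1-yloxy)silane | CC#CCCO[Si](C)(C)C(C)(C)C | intermediate
6 | (E)-alkenylzirconocene chloride (Zr on the methyl-bearing carbon, cis to H) | C/C(=C\CCO[Si](C)(C)C(C)(C)C)[Zr](Cl)(C1C=CC=C1)C1C=CC=C1 | intermediate (not isolated)
7 | tert-butyl{[(E)-4-iodopent-3-en-1-yl]oxy}dimethylsilane | C/C(I)=C\CCO[Si](C)(C)C(C)(C)C | intermediate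
8 | methyl bromoacetate | COC(=O)CBr | starting material
9 | bromozinc enolate of methyl acetate (Reformatsky reagent) | COC(=O)C[Zn]Br | intermediate (not isolated)
10 | methyl (E)-6-[(tert-butyldimethylsilyl)oxy]-3-methylhex-3-enoate | COC(=O)C/C(C)=C/CCO[Si](C)(C)C(C)(C)C | intermediate
11 | methyl (E)-6-hydroxy-3-methylhex-3-enoate | COC(=O)C/C(C)=C/CCO | intermediate
12 | methyl (E)-3-methyl-6-oxohex-3-enoate | COC(=O)C/C(C)=C/CC=O | intermediate
13 | methyl (3E,6S)-6-hydroxy-3-methyl-7-[(phenylsulfonyl)methyl]octa-3,7-dienoate | C=C(CS(=O)(=O)c1ccccc1)[C@@H](O)C/C=C(\C)CC(=O)OC | intermediate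
14 | methyl (3E,6S)-3-methyl-6-[(methylsulfonyl)oxy]-7-[(phenylsulfonyl)methyl]octa-3,7-dienoate | C=C(CS(=O)(=O)c1ccccc1)[C@@H](OS(C)(=O)=O)C/C=C(\C)CC(=O)OC | intermediate
15 | methyl 2-[(2S,3S)-2-methyl-3-{(2S)-2-[(methylsulfonyl)oxy]-3-[(phenylsulfonyl)methyl]but-3-en-1-yl}oxiran-2-yl]acetate | C=C(CS(=O)(=O)c1ccccc1)[C@@H](OS(C)(=O)=O)C[C@@H]1O[C@@]1(C)CC(=O)OC | intermediate
16 | methyl (3R,4S,6S)-3-hydroperoxy-4-hydroxy-3-methyl-6-[(methylsulfonyl)oxy]-7-[(phenylsulfonyl)methyl]oct-7-enoate | C=C(CS(=O)(=O)c1ccccc1)[C@@H](OS(C)(=O)=O)C[C@H](O)[C@](C)(OO)CC(=O)OC | intermediate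
17 | methyl 2-{(3R,4S,6R)-4-hydroxy-3-methyl-6-[3-(phenylsulfonyl)prop-1-en-2-yl]-1,2-dioxan-3-yl}acetate | C=C(CS(=O)(=O)c1ccccc1)[C@H]1C[C@H](O)[C@@](C)(CC(=O)OC)OO1 | intermediate (not isolated)
18 | (1R,4R,6S)-1-methyl-4-[3-(phenylsulfonyl)prop-1-en-2-yl]-2,3,7-trioxabicyclo[4.3.0]nonan-8-one | C=C(CS(=O)(=O)c1ccccc1)[C@H]1C[C@@H]2OC(=O)C[C@@]2(C)OO1 | intermediate
19 | levopimaric acid (abieta-8(14),12-dien-18-oic acid) | CC(C)C1=CC[C@H]2C(=C1)CC[C@@H]3[C@@]2(CCC[C@@]3(C)C(=O)O)C | starting material
20 | methyl levopimarate | CC(C)C1=CC[C@H]2C(=C1)CC[C@@H]3[C@@]2(CCC[C@@]3(C)C(=O)OC)C | intermediate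
21 | keto diester: trans-decalin, 4α-CO2Me, 4β-Me, 5α-H, 10β-Me, 8-oxo, 9β-CH2CO2Me | COC(=O)C[C@@H]1[C@@]2(C)CCC[C@@](C)(C(=O)OC)[C@@H]2CCC1=O | intermediate
22 | 8-(trimethylsilyloxy) C7=C8 enol ether of 21 | COC(=O)C[C@@H]1[C@@]2(C)CCC[C@@](C)(C(=O)OC)[C@@H]2CC=C1O[Si](C)(C)C | intermediate (not isolated)
23 | enone: C6=C7, 8-oxo | COC(=O)C[C@@H]1[C@@]2(C)CCC[C@@](C)(C(=O)OC)[C@@H]2C=CC1=O | intermediate
24 | 6α-(pinacolboryl)-8-ketone | COC(=O)C[C@@H]1[C@@]2(C)CCC[C@@](C)(C(=O)OC)[C@@H]2[C@@H](B3OC(C)(C)C(C)(C)O3)CC1=O | intermediate (not isolated)
25 | 6α-hydroxy-8-ketone | COC(=O)C[C@@H]1[C@@]2(C)CCC[C@@](C)(C(=O)OC)[C@@H]2[C@@H](O)CC1=O | intermediate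
26 | 6α-(triethylsilyloxy)-8-ketone | COC(=O)C[C@@H]1[C@@]2(C)CCC[C@@](C)(C(=O)OC)[C@@H]2[C@@H](O[Si](CC)(CC)CC)CC1=O | intermediate
27 | 6α-(triethylsilyloxy)-8(17)-alkene | COC(=O)C[C@@H]1[C@@]2(C)CCC[C@@](C)(C(=O)OC)[C@@H]2[C@@H](O[Si](CC)(CC)CC)CC1=C | intermediate
28 | 8α-hydroxy-8β-methyl diester (6α-OSiEt3) | COC(=O)C[C@@H]1[C@@]2(C)CCC[C@@](C)(C(=O)OC)[C@@H]2[C@@H](O[Si](CC)(CC)CC)C[C@@]1(C)O | intermediate (not isolated)
29 | 12,8α-lactone (6α-OSiEt3, 8β-Me, C18 methyl ester) | O=C1C[C@@H]2[C@@]3(C)CCC[C@@](C)(C(=O)OC)[C@@H]3[C@@H](O[Si](CC)(CC)CC)C[C@@]2(C)O1 | intermediate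
30 | lactol of 29 (C12 hemiacetal, both anomers) | OC1C[C@@H]2[C@@]3(C)CCC[C@@](C)(C(=O)OC)[C@@H]3[C@@H](O[Si](CC)(CC)CC)C[C@@]2(C)O1 | intermediate
31 | 9β-(iodomethyl) 8α-formate, 6α-OSiEt3 | IC[C@@H]1[C@@]2(C)CCC[C@@](C)(C(=O)OC)[C@@H]2[C@@H](O[Si](CC)(CC)CC)C[C@@]1(C)OC=O | intermediate
32 | 9β-(iodomethyl)-6α,8α-diol | IC[C@@H]1[C@@]2(C)CCC[C@@](C)(C(=O)OC)[C@@H]2[C@@H](O)C[C@@]1(C)O | intermediate
33 | CNP0162504.1 | C=C(CC[C@@H]1[C@@]2(C)CCC[C@@](C)(C(=O)OC)[C@@H]2[C@@H](O)C[C@@]1(C)O)[C@H]1C[C@@H]2OC(=O)C[C@@]2(C)OO1 | target

## Step count and uncertain steps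

Total step count: 22. Longest linear sequence: 11 steps (4 → 33 through steps 2–11 and 22; the decalin line 19 → 33, steps 12–22, is of equal length).

**Step 11 (key step).** The most likely failures are alkoxide-driven fragmentation of the β-hydroxy hydroperoxide before it cyclises, base-induced cleavage at C6'–H of the product, and deprotonation next to the sulfone with migration of the double bond. All three come from exposing a free C4' hydroxyl and the finished peroxide to base for as long as lactonisation needs. Fallback, from 16 to 18: 16 is lactonised first under acid (CSA, CH2Cl2) to the hydroperoxy lactone methanesulfonate F1, which has no free hydroxyl. The dioxane is then closed in a separate, short treatment with Cs2CO3 in DMF at 0 °C, giving 18.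

**Step 22.** The adduct radical at C13 sits next to the O–O bond and may attack it instead of losing the sulfonyl radical. Stannyl radicals may also reduce the peroxide once the iodide is consumed, and addition of a primary radical to a non-activated alkene is slow enough for hydrogen transfer within the decalin to compete. Fallback, from 32 and 15 to 33: the union is moved ahead of peroxide formation. 32 and epoxy sulfonate 15 are coupled under the same ditin conditions to the coupled epoxy methanesulfonate F2. Perhydrolysis (H2O2, H3PMo12O40, Et2O) gives the coupled hydroxy hydroperoxide F3, and the Cs2CO3/CSA closure of step 11 run on F3 gives 33 directly.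

**Step 7.** The alkenyl-metal intermediate carries a sulfinate on the adjacent carbon and may lose it by β-elimination. Zerovalent nickel may also ionise the allylic C–S bond, and facial selectivity with this unusual bromide is untested. Fallback, from 1 and 12 to 13: sulfur is carried at the sulfide level, where neither pathway is favourable. 1 with thiophenol and K2CO3 in acetone gives 2-bromoallyl phenyl sulfide F4. The same chromium-mediated coupling of F4 with 12 gives the sulfide allylic alcohol F5, and buffered Oxone without ketone oxidises sulfur only, returning 13.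

**Step 10.** The allylic methanesulfonate may solvolyse in the acidic peroxide medium (or already in the buffered epoxidation of step 9), and attack at C4' or participation of the ester carbonyl may erode regioselectivity. Fallback, from 13 to 16: the leaving group is installed only after the O–O bond exists in masked form.
- 13 is converted with 4-methoxybenzyl trichloroacetimidate and catalytic CSA into the 4-methoxybenzyl ether F6.
- F6 is epoxidised as in step 9 to the epoxide F7 and opened as in step 10 to the hydroxy hydroperoxide F8.
- TESOTf and 2,6-lutidine cap both OOH and OH, giving the silyl peroxide silyl ether F9.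
- DDQ frees the C6' alcohol F10, and Ms2O/Et3N gives the methanesulfonate F11.
- HF·pyridine removes both silyl groups and returns 16.

**Step 18.** Oxygen capture by the C8 radical may not be selective enough for the α face, which would give the 8β-alcohol and the cis-lactone. Fallback, from 27 to 29: mCPBA attacks the exocyclic alkene from the α face to give the 8α,17-epoxide F12. LiEt3BH at low temperature opens it at C17 and reduces the C12 ester, leaving the hindered C18 ester, to give the 8α,12-diol F13. TEMPO/PhI(OAc)2 then oxidises the primary alcohol and closes the lactone 29.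

## Further compounds

F1 | step 11 | hydroperoxy γ-lactone methanesulfonate (lactone closed, OOH free) | C=C(CS(=O)(=O)c1ccccc1)[C@@H](OS(C)(=O)=O)C[C@@H]1OC(=O)C[C@@]1(C)OO
F2 | step 22 | coupled epoxy methanesulfonate (decalin diol joined at C11–C12) | C=C(CC[C@@H]1[C@@]2(C)CCC[C@@](C)(C(=O)OC)[C@@H]2[C@@H](O)C[C@@]1(C)O)[C@@H](OS(C)(=O)=O)C[C@@H]1O[C@@]1(C)CC(=O)OC
F3 | step 22 | coupled hydroxy hydroperoxide methanesulfonate | C=C(CC[C@@H]1[C@@]2(C)CCC[C@@](C)(C(=O)OC)[C@@H]2[C@@H](O)C[C@@]1(C)O)[C@@H](OS(C)(=O)=O)C[C@H](O)[C@](C)(OO)CC(=O)OC
F4 | step 7 | 2-bromoallyl phenyl sulfide | C=C(Br)CSc1ccccc1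
F5 | step 7 | methyl (3E,6S)-6-hydroxy-3-methyl-7-[(phenylsulfanyl)methyl]octa-3,7-dienoate | C=C(CSc1ccccc1)[C@@H](O)C/C=C(\C)CC(=O)OC
F6 | step 10 | 4-methoxybenzyl ether of 13 | C=C(CS(=O)(=O)c1ccccc1)[C@@H](OCc1ccc(OC)cc1)C/C=C(\C)CC(=O)OC
F7 | step 10 | (2S,3S)-epoxide of F6 | C=C(CS(=O)(=O)c1ccccc1)[C@@H](OCc1ccc(OC)cc1)C[C@@H]1O[C@@]1(C)CC(=O)OC
F8 | step 10 | (3R,4S)-hydroxy hydroperoxide 4-methoxybenzyl ether | C=C(CS(=O)(=O)c1ccccc1)[C@@H](OCc1ccc(OC)cc1)C[C@H](O)[C@](C)(OO)CC(=O)OC
F9 | step 10 | triethylsilyl peroxide triethylsilyl ether 4-methoxybenzyl ether | C=C(CS(=O)(=O)c1ccccc1)[C@@H](OCc1ccc(OC)cc1)C[C@H](O[Si](CC)(CC)CC)[C@](C)(OO[Si](CC)(CC)CC)CC(=O)OC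
F10 | step 10 | C6' alcohol with triethylsilyl peroxide and triethylsilyl ether | C=C(CS(=O)(=O)c1ccccc1)[C@@H](O)C[C@H](O[Si](CC)(CC)CC)[C@](C)(OO[Si](CC)(CC)CC)CC(=O)OC
F11 | step 10 | C6' methanesulfonate with triethylsilyl peroxide and triethylsilyl ether | C=C(CS(=O)(=O)c1ccccc1)[C@@H](OS(C)(=O)=O)C[C@H](O[Si](CC)(CC)CC)[C@](C)(OO[Si](CC)(CC)CC)CC(=O)OC
F12 | step 18 | 8α,17-epoxide of 27 | COC(=O)C[C@@H]1[C@@]2(C)CCC[C@@](C)(C(=O)OC)[C@@H]2[C@@H](O[Si](CC)(CC)CC)C[C@@]1(C3)O3
F13 | step 18 | 8α,12-diol (6α-OSiEt3, C18 methyl ester) | OCC[C@@H]1[C@@]2(C)CCC[C@@](C)(C(=O)OC)[C@@H]2[C@@H](O[Si](CC)(CC)CC)C[C@@]1(C)O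
A1 | alternative 1 | allylic C6' pinacol boronate with the full carbon skeleton (6,8-bis-triethylsilyl ether) | C=C(CC[C@@H]1[C@@]2(C)CCC[C@@](C)(C(=O)OC)[C@@H]2[C@@H](O[Si](CC)(CC)CC)C[C@@]1(C)O[Si](CC)(CC)CC)[C@@H](B1OC(C)(C)C(C)(C)O1)C/C=C(\C)CC(=O)OC
A2 | alternative 1 | decalin C13 alkenyl pinacol boronate (6,8-bis-triethylsilyl ether) | C=C(CC[C@@H]1[C@@]2(C)CCC[C@@](C)(C(=O)OC)[C@@H]2[C@@H](O[Si](CC)(CC)CC)C[C@@]1(C)O[Si](CC)(CC)CC)B1OC(C)(C)C(C)(C)O1
A3 | alternative 1 | methyl (E)-4-bromo-3-methylbut-3-enoate | COC(=O)C/C(C)=C/Br
A4 | alternative 2 | 18,6α:12,8α-bis-lactone | O=C1C[C@@H]2[C@@]3(C)CCC[C@@]4(C)C(=O)O[C@H]([C@H]34)C[C@@]2(C)O1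
A5 | alternative 2 | 12,8α-lactone with free C18 acid | O=C1C[C@@H]2[C@@]3(C)CCC[C@@](C)(C(=O)O)[C@@H]3CC[C@@]2(C)O1
A6 | alternative 3 | Diels–Alder adduct: trans-decalin with C6 silyl enol ether, C8 silyl ether, C4 gem-diester and C9 ester | COC(=O)[C@@H]1[C@@]2(C)CCCC(C(=O)OC)(C(=O)OC)[C@@H]2C(O[Si](C)(C)C)=C[C@@]1(C)O[Si](C)(C)C(C)(C)C
A7 | alternative 3 | acyclic triene: bis(silyloxy)diene tethered to the E-enoate | COC(=O)/C=C(\C)CCCC(C(=O)OC)(C(=O)OC)/C=C(O[Si](C)(C)C)/C=C(/C)O[Si](C)(C)C(C)(C)C
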